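At 14 min the larch run has made 26.2 mM of product and still holds 53.8 mM of starting material, the reagent charged in the smaller amount (the limiting reagent by the charge). Yet its last 6.60 min add a mere 3.20 mM.

| flask | starting material | partner | free catalyst | time |
|---|---|---|---|---|
| larch | 80.0 mM | 88.0 mM | 0.400 mM |  |
| elm | 80.0 mM | 130 mM | 0.400 mM |  |
| birch | 26.0 mM | 88.0 mM | 0.200 mM | 14 min |

- larch run (time / min: [product] / mM): 0.56: 4.8; 1.1: 7.8; 2.0: 12.4; 3.9: 17.7; 7.4: 23.0; 14: 26.2
- elm run (time / min: [product] / mM): 0.56: 6.0; 1.1: 12.0; 2.0: 17.3; 3.9: 25.5; 7.4: 33.7; 14: 36.6

(standard deviation of a reading: 0.6 mM)

- Overall: starting material + partner -> product, with free catalyst as catalyst.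
- Constant volume, constant temperature.
- What is held in complexes is read along with the free species.
- An order is taken over about fifteen percent of the charge, up and down.

1. how the opening rate goes with [partner] round the charge of the larch run: the exponent of the rate at two percent of starting material gone to product
2. product in the birch run at 14 min, as a share of the starting material charged

Write the balance of starting material, all its forms counted: c(starting material) = charge − c(product). From it take the leftover logarithm L = ln(charge / c(starting material)), which grows in proportion to time under a steady first-order pace.

Begin with the main step alone, partner and catalyst held at their charges. The readings at 1.1 min give a pace of 0.0933 min⁻¹ in the larch run and 0.148 min⁻¹ in the elm run. The birch run has half the catalyst of the larch run, so you take 0.0466 min⁻¹, and over 14 min that turns 47.9% of its starting material.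

Now add the stall as it is read, with no step named for it. At 14 min, L reads 0.397 in the larch run and 0.612 in the elm run. Dividing each by its pace gives 4.25 min and 4.14 min, with mean 4.20 min: this is the working window, the minutes of opening pace a run actually gets. Raising the partner from 88.0 mM to 130 mM shifts it by 0.110 min, so the ratio of the L values stands for the ratio of paces, and it gives an order in partner of 1.11. Put the window in place of 14 min for the birch run, and 47.9% becomes 17.8%.

The rest, the orders in starting material and catalyst, stays untested, since larch and elm share both charges. You add nothing for them and commit to 17.8%.

The forecast says 0.85 and 24%, reasoning that “The stall therefore looks like catalyst loss”. The flask gives an order of 1.1 and 31.8%.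

    2 free catalyst ⇌ catalyst dimer, settled at all times (1.330 × 10⁵ M⁻¹)
    catalyst dimer + starting material + partner → product + catalyst dimer (32580 M⁻² min⁻¹)
    partner → lost reagent (0.1926 min⁻¹)
    2 starting material ⇌ idle substrate dimer, settled at all times (128.0 M⁻¹)

The opening rates of these two runs, taken over the charge, put the window at 4.13 min in the larch run and 4.22 min in the elm run. For the birch run, 31.8% means L = 0.383, which over the window 4.20 min asks for a pace of 0.0912 min⁻¹, twice your 0.0466 min⁻¹ and so faster. Your pace assumed first order in starting material, but the idle substrate dimer ties it up, and the apparent order in starting material is 0.59, against 1.0 without that dimer.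

All runs were generated by integration from invented constants.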